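## The problem

The target is a 7,8-dihydro-6H-isochromen-6-one. Pyran ring A (O2, C1, C3, C4, C4a, C8a) is fused through C4a–C8a to carbocycle B (C4a, C5, C6, C7, C8, C8a). The double bonds C1=C8a, C3=C4 and C4a=C5 form a cross-conjugated push–pull system running from O2 to the C6 carbonyl. This chromophore is the fragile part: amines exchange O2 for nitrogen, hydroxide opens ring A at C1, and electrophiles attack C5, so strong bases and nucleophiles must be avoided once it exists. The only stereocentre is C7 (S), quaternary and oxygenated. No other centre can control it, so it must come from the chiral pool or a catalyst; having no hydrogen, it cannot epimerise afterwards. The C7 oxygen carries an orsellinate, so a tertiary α-ketol must be esterified with a doubly ortho-substituted benzoic acid whose two phenols end up free. The C3 substituent is an (E)-propenyl chain ending in a primary allylic acetate, which is labile to base, ester enolates and zerovalent palladium, and so must be installed late. The enabling feature is that ring A, once ring B is opened at C4a=C5 and C4a is read as a carbonyl, is a 2,5-disubstituted 4-pyranone: O2–C3–C4–C4a is an acylketene and C1=C8a an enol ether, so ring A can be made by a hetero-[4+2] union of a side-chain fragment with a C7-bearing fragment.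

## Retrosynthesis

**Protecting groups and the C7 ester.** The target 29 is traced to its bis(methoxymethyl) ether 28, and 28 is cut at the C7–O acyl bond into tertiary alcohol 22 and acid 25 (used as its chloride 26). Cutting here keeps the hindered aryl ester out of all enolate chemistry. The phenols need protection that survives an alkoxide acylation and leaves in the presence of an acetate, which acetal ethers do and acyl, allyl or silyl groups do not do as cleanly. The forward step must acylate a hindered lithium alkoxide without touching the primary acetate.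

**Acetate and the temporary carboxyl.** Alcohol 22 comes from diol 21 by acetylation of the primary hydroxyl, a discrimination between primary and tertiary alcohols that needs no protecting group. Diol 21 is traced to ester 19 by adding back a tert-butoxycarbonyl group at C5 and silyl groups on both oxygens. The C5 carboxyl is what makes C5 acidic enough to close ring B; the forward step removes it, and both silyl groups, in one acid treatment through acid 20.

**Ring B.** Ester 19 is cut at C4a=C5 to the monocyclic pyranone β-keto ester 18 (Knoevenagel transform). After removal of the silyl group (17), it is cut at C5–C6 to pyranone 16, whose dioxolanone carbonyl is C6 (Claisen transform). This order is preferred over forming C5–C6 last, because the C6 electrophile is already present in 16 as an activated lactone and an acetate enolate selects it over the pyranone. The precursor 16 has one ring fewer and no chromophore. The forward steps require an enolate to add to the lactone and not to ring A, and the enol carbon to attack C4a and not C1.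

**Ring A (key cut).** Pyranone 16 is cut at C4a–C8a and O2–C1 into alkenyl dioxinone 13 (the masked acylketene 14) and enol ether 7. This is the most convergent cut available: it separates the side chain from the stereocentre-bearing half, and both fragments are short. Other pyranone syntheses (cyclodehydration of tricarbonyl compounds) would need dianion chemistry incompatible with the lactone. The forward reaction needs only correct regiochemistry, which polarity dictates, and capture of the ketene before it dimerises.

**The C7 fragment.** Enol ether 7 comes from acetal 6 by loss of methanol. Acetal 6 is cut at the C7–C8 bond into the lactate-derived dioxolanone 2 and iodide 4 (from bromide 3). Dioxolanone 2 comes from (R)-lactic acid 1. The acetal carbon of 2 stores the chirality while C7 is planar, so alkylation anti to the tert-butyl group sets C7; a catalytic method is not needed for a single quaternary centre available this cheaply.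

**The side-chain fragment.** Dioxinone 13 is traced through alcohol 11 to dioxinone 8 and aldehyde 9 (vinylogous aldol, then dehydration), two steps from commercial materials.

**The acyl donor.** Acid 25 comes from ester 24 and methyl orsellinate 23 by etherification and saponification.

## Roads not taken

**Alternative 1:** The cut is C4a=C5 of ring B: bicyclic ester A1 is traced to the pyranone β-keto ester A2. In the forward step, warm acetic anhydride acetylates the pyranone oxygen of A2, the tethered β-keto ester carbon adds to C4a, and acetic acid is lost.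
- Merits: the chromophore is built in one non-basic step from a stable monocyclic precursor, by a known reaction class. The 2-(trimethylsilyl)ethyl ester of A1 would let one fluoride source remove the ester and both silyl ethers.
- Weak points: as a strategy it says how ring B closes but not where A2 comes from. A2 is itself a 2,5-disubstituted pyranone carrying C7, so the two hardest questions are left open. The C4a-versus-C1 ambiguity of the closure remains.
- Comparison: the chosen plan contains the same closure as step 10 (18 to 19), so the two differ only in which bond set organises the synthesis. The fluoride-labile ester of A1 is arguably better than the tert-butyl ester of 19, since it avoids the acidic unmasking of step 11. Against this, the tert-butyl ester resists lactonisation at the open-chain stage and its acidolysis promotes decarboxylation in the same flask, and the chosen plan supplies a convergent source of the pyranone.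

**Alternative 2:** The cut is C6–C7: α-ketol A3 is traced to aldehyde–ketone A4. In the forward step a chiral triazolylidene carbene inverts the polarity of the C6 aldehyde, which then adds to the C7 methyl ketone, closing ring B and setting C7.
- Merits: the stereocentre is made catalytically and enantioselectively, without a chiral-pool auxiliary. A3 is already the free tertiary alcohol with no extra carboxyl, so the Claisen, silylation and decarboxylation steps disappear. If A4 were in hand the endgame would be about three steps shorter than from 16. Such aldehyde–ketone closures to six-membered tertiary α-ketols are known for aryl aldehydes.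
- Weak points: the aldehyde of A4 is a doubly vinylogous formate, a poor electrophile for carbene addition, and as an enal it offers the competing homoenolate pathway. Enantioselection between a methyl and an alkyl group on such a substrate is unproven. A4 is a sensitive 4-ylidene-4H-pyran with a defined exocyclic geometry, and its synthesis is not obviously shorter than that of 16.
- Comparison: this road is more elegant and potentially shorter. The chosen plan sets against it a secure absolute configuration from 1 through a stereospecific alkylation, and the fact that every step belongs to a known reaction class.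

**Alternative 3:** The cut is C5–C6: bis-silyl ether A5 is traced to the 4-methylpyrylium salt A6. In the forward step a tertiary amine deprotonates the 4-methyl group of A6, and the exocyclic carbon (C5) attacks the C6 carboxyl activated as a mixed anhydride.
- Merits: C5 comes from a plain methyl group, so there is no temporary ester and no decarboxylation. Acylation at the exocyclic carbon of deprotonated 4-methylpyrylium salts is classical chemistry. From a pyranone the bicyclic core would take about two steps, against four in the chosen plan (steps 8 to 11), and no acid is needed.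
- Weak points: A6 must carry two silyl ethers and a carboxyl through pyrylium formation, which needs either strong acid or addition of a methyl organometallic to a pyranone. On a compound such as 16 the methyl nucleophile would attack the lactone first. The pyrylium ring is also open to attack at C1 by the amine and by carboxylate.
- Comparison: shorter on paper after ring A. The chosen plan sets against it that its C5 donor, an ester enolate, prefers the lactone carbonyl, the chemoselectivity this substrate naturally offers. Neither road removes the need for a ring A synthesis.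

Key step: step 7

## Route

Assumption: enol ether 7 is drawn as its (E)-isomer; the elimination in step 4 need not be geometrically clean, because this double-bond geometry is erased when methanol is lost in step 7, so the material would be used as obtained.

Step 1
Reactants: 1 (R)-lactic acid
Product: 2 (2R,5R)-2-tert-butyl-5-methyl-1,3-dioxolan-4-one
Conditions: pivalaldehyde, TsOH·H2O (cat.), H2SO4 (cat.), pentane, reflux with azeotropic removal of water; crystallization from pentane/Et2O, −78 °C
Reagents that add atoms: pivalaldehyde CC(C)(C)C=O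
Why: Acid-catalysed acetalisation of an α-hydroxy acid (self-regeneration of stereocentres); thermodynamic control favours the cis arrangement of methyl and tert-butyl, crystallization should deliver it pure, and the new acetal centre (R) stores the chirality of the lactate.

Step 2
Reactants: 3 3-bromo-1,1-dimethoxypropane
Product: 4 3-iodo-1,1-dimethoxypropane
Conditions: NaI, acetone, reflux
Reagents that add atoms: sodium iodide [Na+].[I-]
Why: Finkelstein exchange driven by precipitation of NaBr; the iodide is wanted because the dioxolanone enolate is thermally fragile and alkylates well only with reactive electrophiles.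

Step 3
Reactants: 2 (2R,5R)-2-tert-butyl-5-methyl-1,3-dioxolan-4-one; 4 3-iodo-1,1-dimethoxypropane
Product: 6 (2R,5S)-2-tert-butyl-5-(3,3-dimethoxypropyl)-5-methyl-1,3-dioxolan-4-one, via lithium enolate 5 (not isolated)
Conditions: LiN(iPr)2, THF, −78 °C; then 4, DMPU, −78 → −30 °C
Reagents that add atoms: none
Why: Enolate alkylation of a lactate-derived dioxolanone; the planar enolate is attacked on the face anti to the tert-butyl group, so the chain replaces the former hydrogen with retention and the quaternary centre (future C7) should form as (S); primary alkyl iodides, including ketal-bearing ones, are known electrophiles for this enolate.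

Step 4
Reactants: 6 (2R,5S)-2-tert-butyl-5-(3,3-dimethoxypropyl)-5-methyl-1,3-dioxolan-4-one
Product: 7 (2R,5S)-2-tert-butyl-5-[(E)-3-methoxyprop-2-enyl]-5-methyl-1,3-dioxolan-4-one
Conditions: TMSOTf, iPr2NEt, CH2Cl2, −20 °C → rt
Reagents that add atoms: none
Why: Silyl triflate/amine conversion of a dimethyl acetal into a methyl enol ether (ionisation to the oxocarbenium ion, then α-deprotonation); the acylal of the dioxolanone ionises far less readily and has no α-hydrogen on its tert-butyl side, so even reversible opening there would be harmless to the quaternary centre.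

Step 5
Reactants: 8 2,2,6-trimethyl-4H-1,3-dioxin-4-one; 9 (tert-butyldimethylsilyloxy)acetaldehyde
Product: 11 6-[3-(tert-butyldimethylsilyloxy)-2-hydroxypropyl]-2,2-dimethyl-4H-1,3-dioxin-4-one (racemic), via lithium dienolate 10 (not isolated)
Conditions: LiN(iPr)2, THF, −78 °C; then 9, −78 °C; AcOH quench
Reagents that add atoms: none
Why: Vinylogous aldol addition: kinetic deprotonation of the 6-methyl group gives the dienolate, which adds to aldehydes through its γ-carbon; the carbinol centre is left racemic because step 6 removes it.

Step 6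
Reactants: 11 6-[3-(tert-butyldimethylsilyloxy)-2-hydroxypropyl]-2,2-dimethyl-4H-1,3-dioxin-4-one
Product: 13 6-[(E)-3-(tert-butyldimethylsilyloxy)prop-1-enyl]-2,2-dimethyl-4H-1,3-dioxin-4-one, via methanesulfonate 12 (not isolated)
Conditions: MsCl, Et3N, CH2Cl2, 0 °C; then DBU, 0 °C → rt
Reagents that add atoms: none
Why: Mesylation followed by E1cB elimination; the protons next to the dioxinone are vinylogously acidic, so elimination runs toward the ring and should give the conjugated, thermodynamically preferred (E)-alkene.

Step 7
Reactants: 13 6-[(E)-3-(tert-butyldimethylsilyloxy)prop-1-enyl]-2,2-dimethyl-4H-1,3-dioxin-4-one; 7 (2R,5S)-2-tert-butyl-5-[(E)-3-methoxyprop-2-enyl]-5-methyl-1,3-dioxolan-4-one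
Product: 16 (2R,5S)-2-tert-butyl-5-({6-[(E)-3-(tert-butyldimethylsilyloxy)prop-1-enyl]-4-oxo-4H-pyran-3-yl}methyl)-5-methyl-1,3-dioxolan-4-one, via acylketene 14 (not isolated), via methoxydihydropyranone 15 (not isolated)
Conditions: 13 (2 equiv) added slowly to 7 in toluene, 110 °C; then PPTS (cat.), 110 °C
Reagents that add atoms: none
Why: At 110 °C dioxinone 13 undergoes retro-[4+2] loss of acetone to alkenyl acylketene 14, an electron-poor 1-oxadiene (O2–C3–C4–C4a) that combines with the electron-rich C1=C8a bond of 7 in an inverse-demand hetero-Diels–Alder reaction to give 15. The closest known reaction type is exactly this: thermal generation of acylketenes from 1,3-dioxin-4-ones, their [4+2] capture by vinyl ethers to 2-alkoxy-2,3-dihydro-4-pyranones, and acid-induced loss of alcohol to 4-pyranones. Ring A closes in a single six-membered cycloaddition that forms C4a–C8a and O2–C1, either concertedly or through a zwitterion whose enolate oxygen attacks the oxocarbenium carbon in a 6-exo-trig sense. No lasting stereocentre is made: the two sp3 ring carbons of 15 are flattened when PPTS catalyses loss of methanol, and the quaternary future C7 has no hydrogen and cannot epimerise. The selectivity needed is regiochemical, C8a to the ketene carbon and the acyl oxygen to C1, and it is fixed by the polarity of both partners, the enol ether being nucleophilic only at its β-carbon and the ketene electrophilic only at its central carbon. The second requirement is that 7 traps 14 faster than 14 dimerises; slow addition of an excess of the cheaper partner 13 to concentrated 7 keeps the ketene dilute and the trap abundant. Neither the acylal lactone nor the silyl ether carries an O–H or N–H that could divert the ketene, and both should tolerate 110 °C and the weak acid.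

Step 8
Reactants: 16 (2R,5S)-2-tert-butyl-5-({6-[(E)-3-(tert-butyldimethylsilyloxy)prop-1-enyl]-4-oxo-4H-pyran-3-yl}methyl)-5-methyl-1,3-dioxolan-4-one
Product: 17 tert-butyl (S)-5-{6-[(E)-3-(tert-butyldimethylsilyloxy)prop-1-enyl]-4-oxo-4H-pyran-3-yl}-4-hydroxy-4-methyl-3-oxopentanoate
Conditions: tert-butyl acetate, LiN(iPr)2 (3.5 equiv each, enolate preformed), THF, −78 °C; AcOH quench at −78 °C
Reagents that add atoms: tert-butyl acetate CC(=O)OC(C)(C)C
Why: Crossed Claisen condensation: the ester enolate adds to the activated acylal-type lactone carbonyl (C6), the ring opens and the hemiacetal alkoxide sheds pivalaldehyde, and the β-keto ester is protected from further attack as its enolate; addition of this enolate to 1,3-dioxolan-4-ones is a known route to γ-hydroxy-β-keto esters, and the tert-butyl ester is chosen because it resists lactonisation to a tetronic acid; C7 is not touched.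

Step 9
Reactants: 17 tert-butyl (S)-5-{6-[(E)-3-(tert-butyldimethylsilyloxy)prop-1-enyl]-4-oxo-4H-pyran-3-yl}-4-hydroxy-4-methyl-3-oxopentanoate
Product: 18 tert-butyl (S)-5-{6-[(E)-3-(tert-butyldimethylsilyloxy)prop-1-enyl]-4-oxo-4H-pyran-3-yl}-4-methyl-3-oxo-4-(triethylsilyloxy)pentanoate
Conditions: TESOTf, 2,6-lutidine, CH2Cl2, −78 → 0 °C
Reagents that add atoms: triethylsilyl triflate CC[Si](CC)(CC)OS(=O)(=O)C(F)(F)F
Why: Silyl triflate/lutidine silylation of a hindered tertiary alcohol; the ether blocks tetronic acid formation and keeps the hydroxyl from adding to the activated pyranone in step 10.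

Step 10
Reactants: 18 tert-butyl (S)-5-{6-[(E)-3-(tert-butyldimethylsilyloxy)prop-1-enyl]-4-oxo-4H-pyran-3-yl}-4-methyl-3-oxo-4-(triethylsilyloxy)pentanoate
Product: 19 tert-butyl (S)-3-[(E)-3-(tert-butyldimethylsilyloxy)prop-1-enyl]-7-methyl-6-oxo-7-(triethylsilyloxy)-7,8-dihydro-6H-isochromene-5-carboxylate
Conditions: Ac2O, 70 °C
Reagents that add atoms: none
Why: Knoevenagel condensation of a 4-pyranone with a 1,3-dicarbonyl carbon in acetic anhydride, the reaction used to make 4-ylidene-4H-pyrans from pyranones and active methylene compounds; O-acetylation makes C4a electrophilic, the enol carbon C5 adds in a six-membered closure and loss of acetic acid gives the C4a=C5 bond, an irreversible step that should drain any reversible addition at C1.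

Step 11
Reactants: 19 tert-butyl (S)-3-[(E)-3-(tert-butyldimethylsilyloxy)prop-1-enyl]-7-methyl-6-oxo-7-(triethylsilyloxy)-7,8-dihydro-6H-isochromene-5-carboxylate
Product: 21 (S)-7-hydroxy-3-[(E)-3-hydroxyprop-1-enyl]-7-methyl-7,8-dihydro-6H-isochromen-6-one, via carboxylic acid 20 (not isolated)
Conditions: TFA/CH2Cl2/H2O (10:20:1), 0 °C → rt; then NaHCO3, aq. MeOH
Reagents that add atoms: none
Why: Acidolysis of the tert-butyl ester and both silyl ethers; the vinylogous β-keto acid 20 should protonate at C5 and decarboxylate readily because the C6 carbonyl and the pyrylium-like ring both act as electron sinks, and protonation of the chromophore at the C6 oxygen disfavours ionisation at the allylic carbon.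

Step 12
Reactants: 21 (S)-7-hydroxy-3-[(E)-3-hydroxyprop-1-enyl]-7-methyl-7,8-dihydro-6H-isochromen-6-one
Product: 22 (E)-3-[(S)-7-hydroxy-7-methyl-6-oxo-7,8-dihydro-6H-isochromen-3-yl]prop-2-enyl acetate
Conditions: Ac2O (1.1 equiv), pyridine, CH2Cl2, 0 °C
Reagents that add atoms: acetic anhydride CC(=O)OC(C)=O
Why: Chemoselective acetylation: the primary allylic alcohol reacts under these conditions while the tertiary α-ketol is inert without a nucleophilic catalyst.

Step 13
Reactants: 23 methyl 2,4-dihydroxy-6-methylbenzoate (methyl orsellinate)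
Product: 24 methyl 2,4-bis(methoxymethoxy)-6-methylbenzoate
Conditions: NaH, MOMCl, DMF, 0 °C → rt
Reagents that add atoms: chloromethyl methyl ether COCCl
Why: Williamson-type etherification of both phenoxides; NaH is used so that the hydrogen-bonded ortho hydroxyl is also alkylated.

Step 14
Reactants: 24 methyl 2,4-bis(methoxymethoxy)-6-methylbenzoate
Product: 25 2,4-bis(methoxymethoxy)-6-methylbenzoic acid
Conditions: KOH, DMSO/H2O, 90 °C; then cold 1 M HCl to pH 4
Reagents that add atoms: potassium hydroxide [K+].[OH-]
Why: Saponification of a hindered benzoate under forcing alkaline conditions, to which the acetal ethers are inert; acidification only to pH 4 in the cold keeps them intact.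

Step 15
Reactants: 22 (E)-3-[(S)-7-hydroxy-7-methyl-6-oxo-7,8-dihydro-6H-isochromen-3-yl]prop-2-enyl acetate; 25 2,4-bis(methoxymethoxy)-6-methylbenzoic acid
Product: 28 (S)-3-[(E)-3-acetoxyprop-1-enyl]-7-methyl-6-oxo-7,8-dihydro-6H-isochromen-7-yl 2,4-bis(methoxymethoxy)-6-methylbenzoate, via acid chloride 26 (not isolated), via lithium alkoxide 27 (not isolated)
Conditions: 25, 1-chloro-N,N,2-trimethylprop-1-en-1-amine, CH2Cl2, rt (gives 26); 22, LiN(SiMe3)2 (1.05 equiv), THF, −78 °C (gives 27); then 26, −78 → 0 °C
Reagents that add atoms: none
Why: Acylation of a lithium tert-alkoxide with an aroyl chloride, the usual way to esters of tertiary alcohols with di-ortho-substituted benzoic acids; the chloride is made under neutral conditions so the acetal ethers survive, one equivalent of the hindered amide base removes only the O–H (far more acidic than the acetate C–H), and no bond to C7 is broken.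

Step 16
Reactants: 28 (S)-3-[(E)-3-acetoxyprop-1-enyl]-7-methyl-6-oxo-7,8-dihydro-6H-isochromen-7-yl 2,4-bis(methoxymethoxy)-6-methylbenzoate
Product: 29 (S)-3-[(E)-3-acetoxyprop-1-enyl]-7-methyl-6-oxo-7,8-dihydro-6H-isochromen-7-yl 2,4-dihydroxy-6-methylbenzoate (CNP0115558.1)
Conditions: TFA/CH2Cl2 (1:10), H2O (5 equiv), 0 °C
Reagents that add atoms: none
Why: Acid hydrolysis of aryl methoxymethyl ethers, the ortho one assisted by the neighbouring ester carbonyl; the acetate and the tertiary aryl ester are stable to cold dilute acid, and water traps the methoxymethyl cation as formaldehyde and methanol before it can alkylate the resorcinol ring.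

## Compound list

1 | (R)-lactic acid | C[C@@H](O)C(O)=O | starting material
2 | (2R,5R)-2-tert-butyl-5-methyl-1,3-dioxolan-4-one | C[C@H]1O[C@@H](C(C)(C)C)OC1=O | intermediate
3 | 3-bromo-1,1-dimethoxypropane | COC(CCBr)OC | starting material
4 | 3-iodo-1,1-dimethoxypropane | COC(CCI)OC | intermediate
5 | lithium (R)-2-tert-butyl-5-methyl-1,3-dioxol-4-olate | CC1=C([O-])O[C@H](C(C)(C)C)O1.[Li+] | intermediate (not isolated)
6 | (2R,5S)-2-tert-butyl-5-(3,3-dimethoxypropyl)-5-methyl-1,3-dioxolan-4-one | COC(OC)CC[C@]1(C)O[C@@H](C(C)(C)C)OC1=O | intermediate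
7 | (2R,5S)-2-tert-butyl-5-[(E)-3-methoxyprop-2-enyl]-5-methyl-1,3-dioxolan-4-one | CO/C=C/C[C@]1(C)O[C@@H](C(C)(C)C)OC1=O | intermediate
8 | 2,2,6-trimethyl-4H-1,3-dioxin-4-one | CC1=CC(=O)OC(C)(C)O1 | starting material
9 | (tert-butyldimethylsilyloxy)acetaldehyde | CC(C)(C)[Si](C)(C)OCC=O | starting material
10 | lithium 2,2-dimethyl-6-methylidene-6H-1,3-dioxin-4-olate | C=C1C=C([O-])OC(C)(C)O1.[Li+] | intermediate (not isolated)
11 | 6-[3-(tert-butyldimethylsilyloxy)-2-hydroxypropyl]-2,2-dimethyl-4H-1,3-dioxin-4-one (racemic) | CC(C)(C)[Si](C)(C)OCC(O)CC1=CC(=O)OC(C)(C)O1 | intermediate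
12 | 1-(tert-butyldimethylsilyloxy)-3-(2,2-dimethyl-4-oxo-4H-1,3-dioxin-6-yl)propan-2-yl methanesulfonate (racemic) | CC(C)(C)[Si](C)(C)OCC(OS(C)(=O)=O)CC1=CC(=O)OC(C)(C)O1 | intermediate (not isolated)
13 | 6-[(E)-3-(tert-butyldimethylsilyloxy)prop-1-enyl]-2,2-dimethyl-4H-1,3-dioxin-4-one | CC(C)(C)[Si](C)(C)OC/C=C/C1=CC(=O)OC(C)(C)O1 | intermediate
14 | (E)-6-(tert-butyldimethylsilyloxy)-3-oxohexa-1,4-dien-1-one | CC(C)(C)[Si](C)(C)OC/C=C/C(=O)C=C=O | intermediate (not isolated)
15 | (2R,5S)-2-tert-butyl-5-({6-[(E)-3-(tert-butyldimethylsilyloxy)prop-1-enyl]-2-methoxy-4-oxo-3,4-dihydro-2H-pyran-3-yl}methyl)-5-methyl-1,3-dioxolan-4-one (mixture at the two transient ring centres) | COC1OC(/C=C/CO[Si](C)(C)C(C)(C)C)=CC(=O)C1C[C@]2(C)O[C@@H](C(C)(C)C)OC2=O | intermediate (not isolated)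
16 | (2R,5S)-2-tert-butyl-5-({6-[(E)-3-(tert-butyldimethylsilyloxy)prop-1-enyl]-4-oxo-4H-pyran-3-yl}methyl)-5-methyl-1,3-dioxolan-4-one | CC(C)(C)[Si](C)(C)OC/C=C/C1=CC(=O)C(C[C@]2(C)O[C@@H](C(C)(C)C)OC2=O)=CO1 | intermediate
17 | tert-butyl (S)-5-{6-[(E)-3-(tert-butyldimethylsilyloxy)prop-1-enyl]-4-oxo-4H-pyran-3-yl}-4-hydroxy-4-methyl-3-oxopentanoate | CC(C)(C)[Si](C)(C)OC/C=C/C1=CC(=O)C(C[C@](C)(O)C(=O)CC(=O)OC(C)(C)C)=CO1 | intermediate
18 | tert-butyl (S)-5-{6-[(E)-3-(tert-butyldimethylsilyloxy)prop-1-enyl]-4-oxo-4H-pyran-3-yl}-4-methyl-3-oxo-4-(triethylsilyloxy)pentanoate | CC(C)(C)[Si](C)(C)OC/C=C/C1=CC(=O)C(C[C@](C)(O[Si](CC)(CC)CC)C(=O)CC(=O)OC(C)(C)C)=CO1 | intermediate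
19 | tert-butyl (S)-3-[(E)-3-(tert-butyldimethylsilyloxy)prop-1-enyl]-7-methyl-6-oxo-7-(triethylsilyloxy)-7,8-dihydro-6H-isochromene-5-carboxylate | CC(C)(C)[Si](C)(C)OC/C=C/C1=CC2=C(C(=O)OC(C)(C)C)C(=O)[C@@](C)(O[Si](CC)(CC)CC)CC2=CO1 | intermediate
20 | (S)-7-hydroxy-3-[(E)-3-hydroxyprop-1-enyl]-7-methyl-6-oxo-7,8-dihydro-6H-isochromene-5-carboxylic acid | OC/C=C/C1=CC2=C(C(O)=O)C(=O)[C@@](C)(O)CC2=CO1 | intermediate (not isolated)
21 | (S)-7-hydroxy-3-[(E)-3-hydroxyprop-1-enyl]-7-methyl-7,8-dihydro-6H-isochromen-6-one | OC/C=C/C1=CC2=CC(=O)[C@@](C)(O)CC2=CO1 | intermediate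
22 | (E)-3-[(S)-7-hydroxy-7-methyl-6-oxo-7,8-dihydro-6H-isochromen-3-yl]prop-2-enyl acetate | CC(=O)OC/C=C/C1=CC2=CC(=O)[C@@](C)(O)CC2=CO1 | intermediate
23 | methyl 2,4-dihydroxy-6-methylbenzoate | COC(=O)c1c(C)cc(O)cc1O | starting material
24 | methyl 2,4-bis(methoxymethoxy)-6-methylbenzoate | COCOc1cc(C)c(C(=O)OC)c(OCOC)c1 | intermediate
25 | 2,4-bis(methoxymethoxy)-6-methylbenzoic acid | COCOc1cc(C)c(C(O)=O)c(OCOC)c1 | intermediate
26 | 2,4-bis(methoxymethoxy)-6-methylbenzoyl chloride | COCOc1cc(C)c(C(Cl)=O)c(OCOC)c1 | intermediate (not isolated)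
27 | lithium (S)-3-[(E)-3-acetoxyprop-1-enyl]-7-methyl-6-oxo-7,8-dihydro-6H-isochromen-7-olate | CC(=O)OC/C=C/C1=CC2=CC(=O)[C@@](C)([O-])CC2=CO1.[Li+] | intermediate (not isolated)
28 | (S)-3-[(E)-3-acetoxyprop-1-enyl]-7-methyl-6-oxo-7,8-dihydro-6H-isochromen-7-yl 2,4-bis(methoxymethoxy)-6-methylbenzoate | CC(=O)OC/C=C/C1=CC2=CC(=O)[C@@](C)(OC(=O)c3c(C)cc(OCOC)cc3OCOC)CC2=CO1 | intermediate
29 | (S)-3-[(E)-3-acetoxyprop-1-enyl]-7-methyl-6-oxo-7,8-dihydro-6H-isochromen-7-yl 2,4-dihydroxy-6-methylbenzoate | CC(=O)OC/C=C/C1=CC2=CC(=O)[C@@](C)(OC(=O)c3c(C)cc(O)cc3O)CC2=CO1 | target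

## Step count and least certain steps

Total step count: 16. Longest linear sequence: 11 steps (steps 1, 3, 4, 7, 8, 9, 10, 11, 12, 15, 16, from 1 to 29).

**Step 7 (key step).** The most likely failure is dimerisation of the acylketene outrunning its capture, because the enol ether is β-substituted next to a neopentyl-like carbon; incomplete loss of methanol is a lesser concern. Fallback, setting out from acetal 6: mild aqueous acid hydrolysis gives (2R,5S)-2-tert-butyl-5-methyl-5-(3-oxopropyl)-1,3-dioxolan-4-one F1. Morpholine with molecular sieves converts it into the morpholine enamine F2. Heating F2 with 13 in toluene lets the far more nucleophilic enamine carbon intercept 14 by C-acylation; ring closure gives the 2-morpholino-2,3-dihydropyranone F3, which loses morpholine on mild acid work-up and rejoins the route at 16. Condensation of enamines with acylketene sources to 4-pyranones is established chemistry.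

**Step 3.** Alkylation with an unactivated primary iodide may be slow against thermal decay of the enolate, and E2 loss of HI from 4 can compete. Fallback, setting out from 2: the same enolate is alkylated with allyl bromide, the most reliable electrophile for it, to give (2R,5S)-5-allyl-2-tert-butyl-5-methyl-1,3-dioxolan-4-one F4. Ozonolysis with Me2S work-up gives 2-[(2R,4S)-2-tert-butyl-4-methyl-5-oxo-1,3-dioxolan-4-yl]acetaldehyde F5, and Wittig methoxymethylenation with Ph3P=CHOMe rejoins the route at 7 without passing through 6.

**Step 8.** The ester enolate may add in conjugate fashion to the unsubstituted C1 position of the pyranone or deprotonate the vinylogous CH2OSi position, and the product may lactonise during work-up. Fallback, setting out from 16: LiOH in aqueous THF at 0 °C opens the lactone to (S)-3-{6-[(E)-3-(tert-butyldimethylsilyloxy)prop-1-enyl]-4-oxo-4H-pyran-3-yl}-2-hydroxy-2-methylpropanoic acid F6. Silylation with TESOTf/2,6-lutidine and a carbonate work-up gives the triethylsilyl-protected acid F7. Carbonyldiimidazole gives the acyl imidazolide F8, which is C-acylated under neutral conditions by Mg(O2CCH2CO2tBu)2 with loss of CO2, rejoining the route at 18 and bypassing 17 and step 9.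

**Step 10.** The enol carbon may attack C1 instead of C4a (both closures are six-membered), leading to opening of ring A, or activation by the anhydride may be too slow. Fallback, setting out from 18: O-methylation of the pyranone with MeOTf gives the 4-methoxypyrylium triflate F9, a discrete electrophile in which C4a carries a leaving group. A hindered amine base then lets the β-keto ester carbon displace methoxide at C4a, the known substitution of 4-alkoxypyrylium salts by active methylene compounds, rejoining the route at 19.

**Step 15.** Acylation of the hindered alkoxide by the hindered chloride may be slow, leaving time for intermolecular acetyl transfer or C-acylation at C5. Fallback, setting out from diol 21: TBDPSCl/imidazole gives the primary silyl ether F10, which has no base-sensitive ester and so tolerates excess base, excess 26 and warming in the alkoxide acylation, giving the aroylated silyl ether F11. HF·pyridine frees the primary alcohol F12, and Ac2O/pyridine rejoins the route at 28.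

## Further compounds

F1 | step 7 | (2R,5S)-2-tert-butyl-5-methyl-5-(3-oxopropyl)-1,3-dioxolan-4-one | O=CCC[C@]1(C)O[C@@H](C(C)(C)C)OC1=O
F2 | step 7 | (2R,5S)-2-tert-butyl-5-methyl-5-[(E)-3-(morpholin-4-yl)prop-2-enyl]-1,3-dioxolan-4-one | C1COCCN1/C=C/C[C@]2(C)O[C@@H](C(C)(C)C)OC2=O
F3 | step 7 | (2R,5S)-2-tert-butyl-5-({6-[(E)-3-(tert-butyldimethylsilyloxy)prop-1-enyl]-2-(morpholin-4-yl)-4-oxo-3,4-dihydro-2H-pyran-3-yl}methyl)-5-methyl-1,3-dioxolan-4-one | O=C1C=C(/C=C/CO[Si](C)(C)C(C)(C)C)OC(N2CCOCC2)C1C[C@]3(C)O[C@@H](C(C)(C)C)OC3=O
F4 | step 3 | (2R,5S)-5-allyl-2-tert-butyl-5-methyl-1,3-dioxolan-4-one | C=CC[C@]1(C)O[C@@H](C(C)(C)C)OC1=O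
F5 | step 3 | 2-[(2R,4S)-2-tert-butyl-4-methyl-5-oxo-1,3-dioxolan-4-yl]acetaldehyde | O=CC[C@]1(C)O[C@@H](C(C)(C)C)OC1=O
F6 | step 8 | (S)-3-{6-[(E)-3-(tert-butyldimethylsilyloxy)prop-1-enyl]-4-oxo-4H-pyran-3-yl}-2-hydroxy-2-methylpropanoic acid | CC(C)(C)[Si](C)(C)OC/C=C/C1=CC(=O)C(C[C@](C)(O)C(O)=O)=CO1
F7 | step 8 | (S)-3-{6-[(E)-3-(tert-butyldimethylsilyloxy)prop-1-enyl]-4-oxo-4H-pyran-3-yl}-2-methyl-2-(triethylsilyloxy)propanoic acid | CC(C)(C)[Si](C)(C)OC/C=C/C1=CC(=O)C(C[C@](C)(O[Si](CC)(CC)CC)C(O)=O)=CO1
F8 | step 8 | (S)-3-{6-[(E)-3-(tert-butyldimethylsilyloxy)prop-1-enyl]-4-oxo-4H-pyran-3-yl}-1-(imidazol-1-yl)-2-methyl-2-(triethylsilyloxy)propan-1-one | CC(C)(C)[Si](C)(C)OC/C=C/C1=CC(=O)C(C[C@](C)(O[Si](CC)(CC)CC)C(=O)n2ccnc2)=CO1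
F9 | step 10 | 5-[(S)-5-tert-butoxy-2-methyl-3,5-dioxo-2-(triethylsilyloxy)pentyl]-2-[(E)-3-(tert-butyldimethylsilyloxy)prop-1-enyl]-4-methoxypyrylium triflate | CC(C)(C)[Si](C)(C)OC/C=C/c1cc(OC)c(C[C@](C)(O[Si](CC)(CC)CC)C(=O)CC(=O)OC(C)(C)C)c[o+]1.[O-]S(=O)(=O)C(F)(F)F
F10 | step 15 | (S)-3-[(E)-3-(tert-butyldiphenylsilyloxy)prop-1-enyl]-7-hydroxy-7-methyl-7,8-dihydro-6H-isochromen-6-one | CC(C)(C)[Si](c1ccccc1)(c1ccccc1)OC/C=C/C1=CC2=CC(=O)[C@@](C)(O)CC2=CO1
F11 | step 15 | (S)-3-[(E)-3-(tert-butyldiphenylsilyloxy)prop-1-enyl]-7-methyl-6-oxo-7,8-dihydro-6H-isochromen-7-yl 2,4-bis(methoxymethoxy)-6-methylbenzoate | CC(C)(C)[Si](c1ccccc1)(c1ccccc1)OC/C=C/C1=CC2=CC(=O)[C@@](C)(OC(=O)c3c(C)cc(OCOC)cc3OCOC)CC2=CO1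
F12 | step 15 | (S)-3-[(E)-3-hydroxyprop-1-enyl]-7-methyl-6-oxo-7,8-dihydro-6H-isochromen-7-yl 2,4-bis(methoxymethoxy)-6-methylbenzoate | OC/C=C/C1=CC2=CC(=O)[C@@](C)(OC(=O)c3c(C)cc(OCOC)cc3OCOC)CC2=CO1
A1 | alternative 1 | 2-(trimethylsilyl)ethyl (S)-3-[(E)-3-(tert-butyldimethylsilyloxy)prop-1-enyl]-7-methyl-6-oxo-7-(triethylsilyloxy)-7,8-dihydro-6H-isochromene-5-carboxylate | CC(C)(C)[Si](C)(C)OC/C=C/C1=CC2=C(C(=O)OCC[Si](C)(C)C)C(=O)[C@@](C)(O[Si](CC)(CC)CC)CC2=CO1
A2 | alternative 1 | 2-(trimethylsilyl)ethyl (S)-5-{6-[(E)-3-(tert-butyldimethylsilyloxy)prop-1-enyl]-4-oxo-4H-pyran-3-yl}-4-methyl-3-oxo-4-(triethylsilyloxy)pentanoate | CC(C)(C)[Si](C)(C)OC/C=C/C1=CC(=O)C(C[C@](C)(O[Si](CC)(CC)CC)C(=O)CC(=O)OCC[Si](C)(C)C)=CO1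
A3 | alternative 2 | (S)-3-[(E)-3-(tert-butyldimethylsilyloxy)prop-1-enyl]-7-hydroxy-7-methyl-7,8-dihydro-6H-isochromen-6-one | CC(C)(C)[Si](C)(C)OC/C=C/C1=CC2=CC(=O)[C@@](C)(O)CC2=CO1
A4 | alternative 2 | (Z)-2-{6-[(E)-3-(tert-butyldimethylsilyloxy)prop-1-enyl]-3-(2-oxopropyl)-4H-pyran-4-ylidene}acetaldehyde | O=C/C=C1\C(CC(C)=O)=COC(/C=C/CO[Si](C)(C)C(C)(C)C)=C1
A5 | alternative 3 | (S)-3-[(E)-3-(tert-butyldimethylsilyloxy)prop-1-enyl]-7-methyl-7-(triethylsilyloxy)-7,8-dihydro-6H-isochromen-6-one | CC(C)(C)[Si](C)(C)OC/C=C/C1=CC2=CC(=O)[C@@](C)(O[Si](CC)(CC)CC)CC2=CO1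
A6 | alternative 3 | 5-[(S)-2-carboxy-2-(triethylsilyloxy)propyl]-2-[(E)-3-(tert-butyldimethylsilyloxy)prop-1-enyl]-4-methylpyrylium tetrafluoroborate | Cc1cc(/C=C/CO[Si](C)(C)C(C)(C)C)[o+]cc1C[C@](C)(O[Si](CC)(CC)CC)C(O)=O.F[B-](F)(F)F
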